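All runs are calculated on assumed constants; the scatter is artificial.

The trap in this flask is to expect the share of target to climb from a low start.

| flask | substrate | other conformer | gas | remark | time |
|---|---|---|---|---|---|
| birch | 0.81 M | 0.050 equiv | 110 mM (held) | run made earlier |  |
| cedar | 0.81 M | 0.20 equiv | 110 mM (held) | run made earlier |  |
| ash | 1.6 M | 0.10 equiv | 110 mM (held) | run made earlier |  |
| flask | 0.81 M | 0.100 equiv | 110 mM (held) |  | 3.0 d |

| run | time / d | target / % | isomer of the product / % |
|---|---|---|---|
| birch | 0.625 | 37.1 | 17.3 |
| birch | 1.25 | 53.1 | 24.7 |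
| birch | 2.00 | 63.1 | 28.2 |
| birch | 3.00 | 66.3 | 30.6 |
| birch | 4.00 | 68.3 | 31.4 |
| cedar | 0.333 | 19.8 | 14.7 |
| cedar | 0.833 | 40.9 | 23.5 |
| cedar | 1.67 | 56.2 | 31.8 |
| cedar | 2.50 | 61.8 | 32.7 |
| cedar | 4.00 | 64.6 | 35.5 |
| ash | 0.250 | 14.5 | 8.2 |
| ash | 0.500 | 28.5 | 14.3 |
| ash | 1.04 | 46.1 | 23.6 |
| ash | 2.08 | 61.1 | 30.6 |
| ash | 4.00 | 65.8 | 33.1 |

(readings scatter by 0.5 percentage points)

1. share of target in target plus isomer of the product at 50 min
2. share of target in target plus isomer of the product at 6.0 h
3. share of target in target plus isomer of the product at 3.0 d
4. which of target and isomer of the product there is more of at 3.0 d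

- at the start none of reagent is dissolved
- steps that have been proposed: substrate + reagent -> target; gas <-> reagent; substrate <-> other conformer; reagent + other conformer -> isomer of the product

On the proposed steps both products take up reagent, so [reagent] cancels from their ratio: isomer of the product forms against target as s·[other conformer]/[substrate]. In the ash run, isomer per target reads 0.502 at the second reading and 0.503 at the last. Dividing the last by the charged 0.10 equiv gives s = 5.03, the selectivity factor, the reactivity of other conformer over that of substrate.

That value assumes the ratio stayed at its charge, so it goes round once more. From first to last reading, the gain of isomer of the product per gain of target, divided by s, reads 0.0898 in birch and 0.0923 in cedar, as estimates of the running [other conformer]/[substrate]. The charge of ash lies nearer to these than the charge of birch does. The flask is charged with the same equivalents as ash, so my own reckoning for it, at 0.100 equiv, is a nearly flat share of 66.5 %, with target ahead.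

The forecast gave 57.5 %, 64 % and 66.7 %, with target ahead: “At 50 min the target share is near the initial 56–58%”. It differs from my reckoning at the early time.

The flask gives shares of 65.7 % at 50 min, 66.3 % at 6.0 h and 67.0 % at 3.0 d, with 65.4 % of target against 32.2 % of isomer of the product at 3.0 d.

    substrate + reagent → target (k = 0.356 M⁻¹ h⁻¹)
    gas ⇌ reagent, rate k2*(csat - [reagent]) (kL = 4.85 h⁻¹)
    substrate ⇌ other conformer (K = 0.164, k = 0.0319 h⁻¹)
    reagent + other conformer → isomer of the product (k = 1.83 M⁻¹ h⁻¹)

In the flask, [other conformer]/[substrate] stands at 0.0965 after 0.300 d, beside the charged 0.100 equiv. For the neighbouring flask, charged with 0.0400 equiv, the same s reckons a share of 83.3 % for the charged ratio. That neighbouring flask gives 79.8 % at 50 min, 72.8 % at 6.0 h and 68.8 % at 3.0 d.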